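Confluentic acid is disconnected at the C1–C6 bond of ring A. The feature exploited is the 1,3-oxygen pattern of ring A: the ester carbon on C1, the C2 hydroxyl, the C4 oxygen and the C6 2-oxoheptyl chain map onto one linear fourteen-carbon chain of alternating carbonyls that already ends at the ring B phenol oxygen. In the key step an amine base folds this aryl 3,5,7-trioxo ester by intramolecular aldol condensation and aromatization, creating ring A with the depside ester in place. The precursor carries the remote ketone as a dioxolane and the ring B acid as a tert-butyl ester, and arises from acylketene capture by the ring B phenol.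

Key step: step 12

Remark on the chemistry: compound 15 is drawn as the all-keto tautomer although it should exist largely as enols; aldol adduct 16 is a transient mixture of diastereomers whose two stereocentres vanish on aromatization; the target itself has no stereocentre.

Step 1
Reactants: 1 ethyl 3-oxooctanoate
Product: 2 ethyl 2-(2-pentyl-1,3-dioxolan-2-yl)acetate
Conditions: HOCH2CH2OH (3 equiv), p-TsOH·H2O (cat.), toluene, reflux, Dean–Stark trap
Reagents that add atoms: ethylene glycol, OCCO
Why: Acid-catalysed ketalization with azeotropic removal of water should convert the ketone of the β-keto ester into its dioxolane while the ester stays untouched.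

Step 2
Reactants: 2 ethyl 2-(2-pentyl-1,3-dioxolan-2-yl)acetate
Product: 3 N-methoxy-N-methyl-2-(2-pentyl-1,3-dioxolan-2-yl)acetamide
Conditions: MeNH(OMe)·HCl (1.5 equiv), iPrMgCl (3 equiv), THF, −20 to 0 °C; aq. NH4Cl
Reagents that add atoms: N,O-dimethylhydroxylamine hydrochloride, CNOC.Cl
Why: The chloromagnesium amide of N,O-dimethylhydroxylamine should add to the ethyl ester and give the Weinreb amide directly (aminolysis of an ester by a magnesium amide), the ketal being inert to base.

Step 3
Reactants: 4 2,2,6-trimethyl-4H-1,3-dioxin-4-one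
Product: 5 2,2-dimethyl-6-(2-oxopropyl)-4H-1,3-dioxin-4-one
Conditions: LiN(SiMe3)2 (1.1 equiv), THF, −78 °C; AcCl (0.5 equiv), −78 °C to rt; aq. NH4Cl
Reagents that add atoms: acetyl chloride, CC(Cl)=O
Why: γ-Deprotonation of the dioxinone gives a lithium dienolate that should be C-acylated at the exocyclic carbon (vinylogous Claisen-type acylation), the acyl chloride being kept below the enolate because the product is the stronger acid.

Step 4
Reactants: 5 2,2-dimethyl-6-(2-oxopropyl)-4H-1,3-dioxin-4-one; 3 N-methoxy-N-methyl-2-(2-pentyl-1,3-dioxolan-2-yl)acetamide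
Product: 6 6-[2,4-dioxo-5-(2-pentyl-1,3-dioxolan-2-yl)pentyl]-2,2-dimethyl-4H-1,3-dioxin-4-one
Conditions: LiN(iPr)2 (2.2 equiv), THF, −78 to −40 °C; then 3 (0.8 equiv), −78 to −20 °C; aq. NH4Cl
Reagents that add atoms: none
Why: The dianion of the keto-dioxinone should react at its terminal, more basic carbon, and the chelated tetrahedral adduct of the Weinreb amide prevents a second addition (γ-acylation of a 1,3-dicarbonyl dianion).

Step 5
Reactants: 7 olivetol (5-pentylbenzene-1,3-diol)
Product: 8 2,4-dihydroxy-6-pentylbenzaldehyde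
Conditions: POCl3 (1.2 equiv), DMF, 0 °C to rt; then H2O, 50 °C
Reagents that add atoms: N,N-dimethylformamide, CN(C)C=O; water, O
Why: Vilsmeier–Haack formylation of the 5-alkylresorcinol should occur at the ring carbon next to the pentyl group, ortho to one hydroxyl and para to the other, as is usual for this substrate class.

Step 6
Reactants: 8 2,4-dihydroxy-6-pentylbenzaldehyde
Product: 9 4-(benzyloxy)-2-hydroxy-6-pentylbenzaldehyde
Conditions: BnBr (1.05 equiv), K2CO3 (1.1 equiv), acetone, rt
Reagents that add atoms: benzyl bromide, BrCc1ccccc1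
Why: The hydroxyl ortho to the formyl group is held in a hydrogen bond and is the weaker acid, so a Williamson etherification with one equivalent of halide should alkylate only the para hydroxyl.

Step 7
Reactants: 9 4-(benzyloxy)-2-hydroxy-6-pentylbenzaldehyde
Product: 10 4-(benzyloxy)-2-methoxy-6-pentylbenzaldehyde
Conditions: MeI (3 equiv), K2CO3 (2 equiv), DMF, 40 °C
Reagents that add atoms: iodomethane, CI
Why: Under more forcing Williamson conditions in a dipolar aprotic solvent the remaining chelated phenol should be methylated.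

Step 8
Reactants: 10 4-(benzyloxy)-2-methoxy-6-pentylbenzaldehyde
Product: 11 4-(benzyloxy)-2-methoxy-6-pentylbenzoic acid
Conditions: NaClO2, NaH2PO4, 2-methyl-2-butene, t-BuOH/H2O, rt
Reagents that add atoms: sodium chlorite, [Na+].[O-]Cl=O
Why: Pinnick oxidation should take the hindered, electron-rich aldehyde to the acid, the alkene scavenging hypochlorous acid so that the ring is not chlorinated.

Step 9
Reactants: 11 4-(benzyloxy)-2-methoxy-6-pentylbenzoic acid
Product: 12 tert-butyl 4-(benzyloxy)-2-methoxy-6-pentylbenzoate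
Conditions: Me2NCH(OtBu)2 (4 equiv), toluene, 80 °C
Reagents that add atoms: N,N-dimethylformamide di-tert-butyl acetal, CN(C)C(OC(C)(C)C)OC(C)(C)C
Why: tert-Butyl esterification by O-alkylation of the carboxylate needs no attack at the doubly ortho-substituted carbonyl carbon and should therefore tolerate the hindrance.

Step 10
Reactants: 12 tert-butyl 4-(benzyloxy)-2-methoxy-6-pentylbenzoate
Product: 13 tert-butyl 4-hydroxy-2-methoxy-6-pentylbenzoate
Conditions: H2 (1 atm), 10% Pd/C, EtOAc, rt
Reagents that add atoms: none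
Why: Catalytic hydrogenolysis should cleave the benzyl aryl ether and leave the tert-butyl ester and the arene intact.

Step 11
Reactants: 6 6-[2,4-dioxo-5-(2-pentyl-1,3-dioxolan-2-yl)pentyl]-2,2-dimethyl-4H-1,3-dioxin-4-one; 13 tert-butyl 4-hydroxy-2-methoxy-6-pentylbenzoate
Product: 15 4-(tert-butoxycarbonyl)-3-methoxy-5-pentylphenyl 3,5,7-trioxo-8-(2-pentyl-1,3-dioxolan-2-yl)octanoate, via acylketene 14 (not isolated)
Conditions: 13 (1.5 equiv), toluene (0.02 M), 110 °C, slow N2 stream, about 1 h; evaporate and use crude at once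
Reagents that add atoms: none
Why: Retro-hetero-Diels–Alder loss of acetone gives acylketene 14, which the phenol should capture at the ketene carbon (acylketene trapping, the known route from dioxinones to aryl β-keto esters); the ester of 13 is twisted out of conjugation so its para hydroxyl stays nucleophilic, and excess phenol with short heating holds back self-lactonization of the ketene.

Step 12
Reactants: 15 4-(tert-butoxycarbonyl)-3-methoxy-5-pentylphenyl 3,5,7-trioxo-8-(2-pentyl-1,3-dioxolan-2-yl)octanoate
Product: 17 tert-butyl 4-({2,4-dihydroxy-6-[(2-pentyl-1,3-dioxolan-2-yl)methyl]benzoyl}oxy)-2-methoxy-6-pentylbenzoate, via cyclic aldol adduct 16 (not isolated)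
Conditions: Et3N (3 equiv), CH2Cl2, 0 °C to rt; pH 6 phosphate buffer work-up; chromatography (excess 13 recovered)
Reagents that add atoms: none
Why: Triethylamine should generate the ammonium enolate of the poly-β-carbonyl chain, whose C2 carbon (between the ester carbon C1 and the C3 ketone) adds to the C7 ketone to give aldol adduct 16; E1cB loss of water and enolization of the C3 and C5 carbonyls then deliver aromatic ring A with its new C1–C6 bond. The closest known reaction type is the base-mediated aldol aromatization of 3,5,7-trioxo alkyl esters to 2,4-dihydroxybenzoates, here applied to an aryl ester. The one ring formed, the six-membered carbocycle ring A, closes in a 6-(enolendo)-exo-trig mode. No stereocentre results, because the two created in 16 are erased by dehydration and aromatization. The step needs the C2-to-C7 aldol to win over three pathways that would expel the ring B phenoxide (Claisen attack of C6 on C1, lactonization of the C5 enol oxygen onto C1 to a 4-hydroxy-2-pyranone, and elimination from the C2 enolate to the acylketene) and over a C8-to-C3 aldol. It is secured by the dioxolane, which leaves C9 non-electrophilic and C8 only singly activated so that C7 is the one ketone facing a doubly activated carbon six atoms away, by the weak amine base in a non-nucleophilic solvent at low temperature, and by the ring B ester being twisted out of conjugation by its two ortho groups, which keeps the aryloxide a modest leaving group.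

Step 13
Reactants: 17 tert-butyl 4-({2,4-dihydroxy-6-[(2-pentyl-1,3-dioxolan-2-yl)methyl]benzoyl}oxy)-2-methoxy-6-pentylbenzoate
Product: 18 tert-butyl 4-({2-hydroxy-4-methoxy-6-[(2-pentyl-1,3-dioxolan-2-yl)methyl]benzoyl}oxy)-2-methoxy-6-pentylbenzoate
Conditions: MeI (1.2 equiv), K2CO3 (1.5 equiv), acetone, rt
Reagents that add atoms: iodomethane, CI
Why: The C4 hydroxyl of ring A is free and the more acidic, whereas the C2 hydroxyl is hydrogen-bonded to the ester carbonyl, so a Williamson O-methylation with about one equivalent of halide should give the 4-methyl ether only.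

Step 14
Reactants: 18 tert-butyl 4-({2-hydroxy-4-methoxy-6-[(2-pentyl-1,3-dioxolan-2-yl)methyl]benzoyl}oxy)-2-methoxy-6-pentylbenzoate
Product: 19 confluentic acid, 4-{[2-hydroxy-4-methoxy-6-(2-oxoheptyl)benzoyl]oxy}-2-methoxy-6-pentylbenzoic acid
Conditions: TFA/CH2Cl2/H2O (10:10:1), 0 °C to rt, short reaction time; evaporate cold
Reagents that add atoms: water, O
Why: Aqueous trifluoroacetic acid should hydrolyse the dioxolane and cleave the tert-butyl ester by alkyl–oxygen fission with loss of isobutene (acidolysis), while the aryl ester, which reacts only at acyl carbon, survives; cold and short exposure limits enol-lactonization of the freed ketone onto the depside carbonyl.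

Compound list
1 | ethyl 3-oxooctanoate | CCCCCC(=O)CC(=O)OCC | starting material
2 | ethyl 2-(2-pentyl-1,3-dioxolan-2-yl)acetate | CCCCCC1(CC(=O)OCC)OCCO1 | intermediate
3 | N-methoxy-N-methyl-2-(2-pentyl-1,3-dioxolan-2-yl)acetamide | CCCCCC1(CC(=O)N(C)OC)OCCO1 | intermediate
4 | 2,2,6-trimethyl-4H-1,3-dioxin-4-one | CC1=CC(=O)OC(C)(C)O1 | starting material
5 | 2,2-dimethyl-6-(2-oxopropyl)-4H-1,3-dioxin-4-one | CC(=O)CC1=CC(=O)OC(C)(C)O1 | intermediate
6 | 6-[2,4-dioxo-5-(2-pentyl-1,3-dioxolan-2-yl)pentyl]-2,2-dimethyl-4H-1,3-dioxin-4-one | CCCCCC1(CC(=O)CC(=O)CC2=CC(=O)OC(C)(C)O2)OCCO1 | intermediate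
7 | olivetol (5-pentylbenzene-1,3-diol) | CCCCCc1cc(O)cc(O)c1 | starting material
8 | 2,4-dihydroxy-6-pentylbenzaldehyde | CCCCCc1cc(O)cc(O)c1C=O | intermediate
9 | 4-(benzyloxy)-2-hydroxy-6-pentylbenzaldehyde | CCCCCc1cc(OCc2ccccc2)cc(O)c1C=O | intermediate
10 | 4-(benzyloxy)-2-methoxy-6-pentylbenzaldehyde | CCCCCc1cc(OCc2ccccc2)cc(OC)c1C=O | intermediate
11 | 4-(benzyloxy)-2-methoxy-6-pentylbenzoic acid | CCCCCc1cc(OCc2ccccc2)cc(OC)c1C(=O)O | intermediate
12 | tert-butyl 4-(benzyloxy)-2-methoxy-6-pentylbenzoate | CCCCCc1cc(OCc2ccccc2)cc(OC)c1C(=O)OC(C)(C)C | intermediate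
13 | tert-butyl 4-hydroxy-2-methoxy-6-pentylbenzoate | CCCCCc1cc(O)cc(OC)c1C(=O)OC(C)(C)C | intermediate
14 | acylketene, 3,5,7-trioxo-8-(2-pentyl-1,3-dioxolan-2-yl)oct-1-en-1-one | CCCCCC1(CC(=O)CC(=O)CC(=O)C=C=O)OCCO1 | intermediate (not isolated)
15 | 4-(tert-butoxycarbonyl)-3-methoxy-5-pentylphenyl 3,5,7-trioxo-8-(2-pentyl-1,3-dioxolan-2-yl)octanoate | CCCCCC1(CC(=O)CC(=O)CC(=O)CC(=O)Oc2cc(CCCCC)c(C(=O)OC(C)(C)C)c(OC)c2)OCCO1 | intermediate
16 | cyclic aldol adduct, 4-(tert-butoxycarbonyl)-3-methoxy-5-pentylphenyl 2-hydroxy-4,6-dioxo-2-[(2-pentyl-1,3-dioxolan-2-yl)methyl]cyclohexane-1-carboxylate (mixture of diastereomers) | CCCCCC1(CC2(O)CC(=O)CC(=O)C2C(=O)Oc2cc(CCCCC)c(C(=O)OC(C)(C)C)c(OC)c2)OCCO1 | intermediate (not isolated)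
17 | tert-butyl 4-({2,4-dihydroxy-6-[(2-pentyl-1,3-dioxolan-2-yl)methyl]benzoyl}oxy)-2-methoxy-6-pentylbenzoate | CCCCCC1(Cc2cc(O)cc(O)c2C(=O)Oc2cc(CCCCC)c(C(=O)OC(C)(C)C)c(OC)c2)OCCO1 | intermediate
18 | tert-butyl 4-({2-hydroxy-4-methoxy-6-[(2-pentyl-1,3-dioxolan-2-yl)methyl]benzoyl}oxy)-2-methoxy-6-pentylbenzoate | CCCCCC1(Cc2cc(OC)cc(O)c2C(=O)Oc2cc(CCCCC)c(C(=O)OC(C)(C)C)c(OC)c2)OCCO1 | intermediate
19 | confluentic acid | CCCCCC(=O)Cc1cc(OC)cc(O)c1C(=O)Oc1cc(CCCCC)c(C(=O)O)c(OC)c1 | target

Total step count: 14. Longest linear sequence: 10 steps (steps 5 to 14, from olivetol 7).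

Steps most likely to fail

Step 12 (key step). The ring B phenoxide may be expelled before the carbocycle closes, through lactonization of the C5 enol oxygen onto the ester carbon, Claisen closure from C6, or elimination from the C2 enolate to the ketene. The fallback runs the same aldol folding where the ester carbon carries no leaving group, and sets out from 6 and 13. Treating diketo-dioxinone 6 with Et3N in CH2Cl2 should aromatize it to 7-hydroxy-2,2-dimethyl-5-[(2-pentyl-1,3-dioxolan-2-yl)methyl]-4H-1,3-benzodioxin-4-one F1. MeI and K2CO3 in acetone should give 7-methoxy-2,2-dimethyl-5-[(2-pentyl-1,3-dioxolan-2-yl)methyl]-4H-1,3-benzodioxin-4-one F2. KOH in aqueous DMSO, followed by cold acidification to pH 4, should open the acetonide to 2-hydroxy-4-methoxy-6-[(2-pentyl-1,3-dioxolan-2-yl)methyl]benzoic acid F3. Esterification of F3 with phenol 13 (DCC, cat. DMAP, CH2Cl2) should then give 18, where the route is rejoined.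

Step 11. The acylketene may cyclize onto its own C5 enol oxygen to a 4-hydroxy-2-pyranone faster than the weakly nucleophilic phenol adds, and the aryl β-keto ester may revert thermally to the ketene. The fallback captures the ketene with a better nucleophile and builds the depside ester afterwards; it sets out from 6 and 13. Heating 6 with benzyl alcohol (3 equiv) in toluene at 110 °C should give benzyl 3,5,7-trioxo-8-(2-pentyl-1,3-dioxolan-2-yl)octanoate F4. Et3N in CH2Cl2 should aromatize it to benzyl 2,4-dihydroxy-6-[(2-pentyl-1,3-dioxolan-2-yl)methyl]benzoate F5. MeI and K2CO3 should give benzyl 2-hydroxy-4-methoxy-6-[(2-pentyl-1,3-dioxolan-2-yl)methyl]benzoate F6. Hydrogenolysis (H2, 10% Pd/C, EtOAc) should free the acid F3, and DCC coupling of F3 with 13 returns to the route at 18.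

Step 4. The dianion may act as a base toward the α-methylene of the Weinreb amide, which stalls the acylation and can open the dioxolane by β-elimination. The fallback replaces acylation by aldol addition and oxidation, and sets out from 2 and 5. Reduction of ester 2 with iBu2AlH (1.05 equiv, CH2Cl2, −78 °C) should give 2-(2-pentyl-1,3-dioxolan-2-yl)acetaldehyde F7. Addition of the dianion of 5 (LiN(iPr)2, THF, −78 °C) to F7, which is fast enough to outrun proton transfer, should give racemic 6-[4-hydroxy-2-oxo-5-(2-pentyl-1,3-dioxolan-2-yl)pentyl]-2,2-dimethyl-4H-1,3-dioxin-4-one F8. Oxidation of F8 with Dess–Martin periodinane (NaHCO3, CH2Cl2, 0 °C) should give 6, where the route is rejoined.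

Further compounds
F1 | step 12 | 7-hydroxy-2,2-dimethyl-5-[(2-pentyl-1,3-dioxolan-2-yl)methyl]-4H-1,3-benzodioxin-4-one | CCCCCC1(Cc2cc(O)cc3OC(C)(C)OC(=O)c23)OCCO1
F2 | step 12 | 7-methoxy-2,2-dimethyl-5-[(2-pentyl-1,3-dioxolan-2-yl)methyl]-4H-1,3-benzodioxin-4-one | CCCCCC1(Cc2cc(OC)cc3OC(C)(C)OC(=O)c23)OCCO1
F3 | step 12 | 2-hydroxy-4-methoxy-6-[(2-pentyl-1,3-dioxolan-2-yl)methyl]benzoic acid | CCCCCC1(Cc2cc(OC)cc(O)c2C(=O)O)OCCO1
F4 | step 11 | benzyl 3,5,7-trioxo-8-(2-pentyl-1,3-dioxolan-2-yl)octanoate | CCCCCC1(CC(=O)CC(=O)CC(=O)CC(=O)OCc2ccccc2)OCCO1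
F5 | step 11 | benzyl 2,4-dihydroxy-6-[(2-pentyl-1,3-dioxolan-2-yl)methyl]benzoate | CCCCCC1(Cc2cc(O)cc(O)c2C(=O)OCc2ccccc2)OCCO1
F6 | step 11 | benzyl 2-hydroxy-4-methoxy-6-[(2-pentyl-1,3-dioxolan-2-yl)methyl]benzoate | CCCCCC1(Cc2cc(OC)cc(O)c2C(=O)OCc2ccccc2)OCCO1
F7 | step 4 | 2-(2-pentyl-1,3-dioxolan-2-yl)acetaldehyde | CCCCCC1(CC=O)OCCO1
F8 | step 4 | 6-[4-hydroxy-2-oxo-5-(2-pentyl-1,3-dioxolan-2-yl)pentyl]-2,2-dimethyl-4H-1,3-dioxin-4-one (racemic) | CCCCCC1(CC(O)CC(=O)CC2=CC(=O)OC(C)(C)O2)OCCO1
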